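**Retrosynthetic overview**
- The target is a trans-fused daucane. Ring A is the cyclopentane C1–C5 (C1 quaternary with a β-methyl, C4 carbinol with isopropyl, C5 ring-fusion CH). Ring B is the cycloheptene C1, C5–C10 (C6 anisoate, C8(CH3)=C9, C10 allylic carbinol). β is the face of the C1 methyl.
- Feature: C8=C9 sits between the C10 carbinol and quaternary C1, and C5(H)–C6(O) is the hydration product of a C5=C6 alkene. Ring B is therefore a masked cyclohepta-1,4-diene (C5=C6–C7–C8=C9–C10–C1), the signature of a cis-divinylcyclopropane Cope shift.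
- Disconnections: silyl ethers and the C6 anisoate last; the C8 methyl from a C8 ester; C5–H/C6–OH from C5=C6 by hydroboration; C1–C10 by the Cope shift; C7–C8 and a temporary C6–C8 by rhodium vinylcarbenoid addition to the vinyl group of a 2-methyl-1-vinylcyclopentene.
- Ring order: ring A first, by ring contraction of (S)-terpinen-4-ol (ozonolysis, aldol condensation), which supplies C4 with its oxygen and isopropyl group; then the transient cyclopropane; then ring B by its ring expansion.

Key step: step 7

Assumption: the sense of induction follows the model for donor–acceptor carbenoids in which Rh2(S-DOSP)4 (DOSP = N-(4-dodecylphenylsulfonyl)prolinate, divalent rhodium) converts styrene and methyl aryldiazoacetates into (1R,2S)-cyclopropanes; on that model the S catalyst gives cyclopropane 15, and if the sense proved opposite the R catalyst would be used with nothing else changed.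
Assumption: (S)-terpinen-4-ol of high enantiomeric purity is used; any minor enantiomer becomes a diastereomer under the chiral catalyst of step 7 and is removed there.

**Step 1**
Reactants: 1 (S)-terpinen-4-ol
Product: 2 (S)-terpinen-4-yl triethylsilyl ether
Conditions: TESOTf, 2,6-lutidine, CH2Cl2, 0 °C → rt
Reagents that add atoms: triethylsilyl trifluoromethanesulfonate, CC[Si](CC)(CC)OS(=O)(=O)C(F)(F)F
Why: O-silylation of the tertiary alcohol with the silyl triflate masks the hydroxyl, which would otherwise form a hemiketal after ring cleavage and insert into the carbenoid in step 7; no stereocentre is touched.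

**Step 2**
Reactants: 2 (S)-terpinen-4-yl triethylsilyl ether
Product: 4 (S)-3-isopropyl-6-oxo-3-(triethylsilyloxy)heptanal, via ozonide 3 (not isolated)
Conditions: O3, CH2Cl2, −78 °C; then PPh3, −78 °C → rt
Reagents that add atoms: ozone, [O-][O+]=O
Why: Criegee ozonolysis of the only alkene and phosphine reduction of the ozonide should give the 1,6-keto aldehyde; the carbinol centre (future C4) is not involved.

**Step 3**
Reactants: 4 (S)-3-isopropyl-6-oxo-3-(triethylsilyloxy)heptanal
Product: 6 (R)-5-isopropyl-2-methyl-5-(triethylsilyloxy)cyclopent-1-ene-1-carbaldehyde, via aldol 5 (not isolated)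
Conditions: piperidine (cat.), AcOH (cat.), toluene, 4 Å molecular sieves, rt → 50 °C
Reagents that add atoms: none
Why: Enamine-mediated intramolecular aldol condensation: the aldehyde enamine carbon (C5) adds to the methyl ketone (C1) in a 5-exo-trig closure and dehydration gives the conjugated enal, a ring contraction well established for 6-oxoheptanals; the mild amine/acid pair is chosen to limit β-elimination of the silyloxy group, and C4 is retained.

**Step 4**
Reactants: 6 (R)-5-isopropyl-2-methyl-5-(triethylsilyloxy)cyclopent-1-ene-1-carbaldehyde; 7 methyltriphenylphosphonium bromide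
Product: 9 (R)-1-isopropyl-3-methyl-2-vinylcyclopent-2-en-1-yl triethylsilyl ether, via methylenetriphenylphosphorane 8 (not isolated)
Conditions: KOtBu, THF, 0 °C; then 6, 0 °C → rt
Reagents that add atoms: none
Why: Wittig methylenation of the aldehyde, whose α-carbon is sp2 and cannot be deprotonated, should give the 1,3-diene with C6=C7 as a free terminal vinyl group; no stereocentre changes.

**Step 5**
Reactants: 10 ethyl diazoacetate; 11 (tert-butyldimethylsilyloxy)acetaldehyde
Product: 12 ethyl 4-(tert-butyldimethylsilyloxy)-2-diazo-3-hydroxybutanoate (racemic)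
Conditions: DBU (cat.), MeCN, rt
Reagents that add atoms: none
Why: Base-catalysed aldol-type addition of the acidic C–H of the diazo ester to the aldehyde should give the β-hydroxy α-diazo ester; its carbinol centre is removed in the next step, so the racemate suffices.

**Step 6**
Reactants: 12 ethyl 4-(tert-butyldimethylsilyloxy)-2-diazo-3-hydroxybutanoate
Product: 14 ethyl (E)-4-(tert-butyldimethylsilyloxy)-2-diazobut-3-enoate, via dichlorophosphate 13 (not isolated)
Conditions: POCl3, Et3N, CH2Cl2, −10 → 0 °C
Reagents that add atoms: none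
Why: Phosphorylation of the alcohol and amine-induced E2 elimination, the standard dehydration of β-hydroxy α-diazo esters to vinyldiazoacetates, should give the conjugated silyl enol ether, the E isomer being favoured because the silyloxy and diazo ester groups lie anti in the elimination transition state; the product is kept cold, base-washed and used at once.

**Step 7**
Reactants: 9 (R)-1-isopropyl-3-methyl-2-vinylcyclopent-2-en-1-yl triethylsilyl ether; 14 ethyl (E)-4-(tert-butyldimethylsilyloxy)-2-diazobut-3-enoate
Product: 16 bicyclic diene ester (ethyl 10α-(tert-butyldimethylsilyloxy)-4α-isopropyl-1β-methyl-4β-(triethylsilyloxy)bicyclo[5.3.0]deca-5,8-diene-8-carboxylate in daucane numbering), via cis-divinylcyclopropane 15 (not isolated)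
Conditions: Rh2(S-DOSP)4 (1 mol %), hexanes, slow addition of 14 (1.5 equiv), −40 °C → rt; then 60 °C
Reagents that add atoms: none
Why: The catalyst converts 14 into a donor–acceptor rhodium vinylcarbenoid that transfers C8 to the terminal C6=C7 bond of 9 in a concerted asynchronous [2+1] addition (bonds C7–C8 and C6–C8), the siloxyvinyl group ending cis to the cyclopentenyl group as is general for these carbenoids; cis-divinylcyclopropane 15 then undergoes a [3,3]-sigmatropic (Cope) shift through a boat transition state that forms C1–C10 and breaks C6–C8. The closest known reaction type is the rhodium-catalysed tandem cyclopropanation/Cope rearrangement (formal [4+3] cycloaddition) of vinyldiazoacetates with 1,3-dienes, including 1-vinylcycloalkenes whose ring terminus is fully substituted. The three-membered ring is closed by carbene [2+1] addition, and ring B is closed by strain-driven pericyclic ring expansion of that cyclopropane, not by a polar or radical cyclisation. The two cyclopropane centres are set by the chiral prolinate catalyst, which selects the face of the vinyl group; the boat relays them suprafacially so that C10 bonds to the α face of C1, and because the siloxy group and ring carbon C2 are both E on their alkenes, O-10 ends cis to C2 and trans to the C1 methyl. The step needs chemoselectivity for the monosubstituted vinyl group (the tetrasubstituted ring alkene is inert to these carbenoids), cis diastereoselectivity (inherent to the carbenoid class) and catalyst control over the neighbouring C4 centre; the hydrocarbon solvent suppresses vinylogous attack at C10, and a cyclopropane arising from any Z enol ether would not rearrange at this temperature and is separated here.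

**Step 8**
Reactants: 16 bicyclic diene ester
Product: 18 6α-alcohol (ethyl 10α-(tert-butyldimethylsilyloxy)-6α-hydroxy-4α-isopropyl-1β-methyl-4β-(triethylsilyloxy)-5α-H-bicyclo[5.3.0]dec-8-ene-8-carboxylate), via alkylborane 17 (not isolated)
Conditions: BH3·SMe2, THF, 0 °C → rt; then 30% H2O2, aq NaOAc, 0 °C → rt
Reagents that add atoms: hydrogen peroxide, OO
Why: Hydroboration–oxidation: borane adds syn to the electron-rich trisubstituted C5=C6 bond (boron on C6, hydrogen on C5) faster than to the electron-poor enoate, and from the α face away from the C1 methyl and the C4 silyloxy group as in Δ5-steroids; oxidation with retention then sets C5–H α (trans fusion) and C6–OH α.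

**Step 9**
Reactants: 18 6α-alcohol
Product: 19 diol (10α-(tert-butyldimethylsilyloxy)-4β-(triethylsilyloxy)-5α-dauc-8-ene-6α,14-diol; C14 is the CH2OH on C8)
Conditions: i-Bu2AlH, CH2Cl2, −78 → 0 °C; aq potassium sodium tartrate
Reagents that add atoms: none
Why: 1,2-Reduction of the conjugated ester by the aluminium hydride should give the primary allylic alcohol without conjugate reduction; silyl ethers and stereocentres are unaffected.

**Step 10**
Reactants: 19 diol
Product: 21 10α-(tert-butyldimethylsilyloxy)-4β-(triethylsilyloxy)-5α-dauc-8-en-6α-ol, via mesylate 20 (not isolated)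
Conditions: MsCl, Et3N, THF, −40 °C; then LiEt3BH, −40 → 0 °C
Reagents that add atoms: none
Why: The primary allylic hydroxyl is sulfonylated in preference to the hindered secondary C6 hydroxyl and the mesylate is displaced by hydride in an SN2 reaction at the open CH2 (C9 is shielded by the C10 silyl ether), so that C8 gains its methyl group and C8=C9 stays in place.

**Step 11**
Reactants: 21 10α-(tert-butyldimethylsilyloxy)-4β-(triethylsilyloxy)-5α-dauc-8-en-6α-ol; 22 4-methoxybenzoyl chloride
Product: 23 10α-(tert-butyldimethylsilyloxy)-4β-(triethylsilyloxy)-5α-dauc-8-en-6α-yl 4-methoxybenzoate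
Conditions: Et3N, DMAP (cat.), CH2Cl2, 0 → 40 °C
Reagents that add atoms: none
Why: DMAP-catalysed acylation (nucleophilic catalysis) of the only free hydroxyl installs the anisoate with retention at C6.

**Step 12**
Reactants: 23 bis-silyl anisoate
Product: 24 4β,10α-dihydroxy-5α-dauc-8-en-6α-yl 4-methoxybenzoate (CNP0211568.1)
Conditions: Bu4NF, AcOH, THF, rt → 45 °C
Reagents that add atoms: none
Why: Fluoride-mediated cleavage of both silyl ethers (Si–F bond formation) under acetic acid buffering should free the tertiary C4 and allylic C10 hydroxyls without acyl migration or ester cleavage; no stereocentre is affected.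

**Compound list**
1 | (S)-terpinen-4-ol | CC1=CC[C@](O)(C(C)C)CC1 | starting material
2 | (S)-terpinen-4-yl triethylsilyl ether | CC1=CC[C@](O[Si](CC)(CC)CC)(C(C)C)CC1 | intermediate
3 | ozonide of 2: 4-isopropyl-1-methyl-4-(triethylsilyloxy)-7,8,9-trioxabicyclo[4.2.1]nonane (C4 as in 2, new centres unassigned) | CC12CC[C@@](O[Si](CC)(CC)CC)(C(C)C)CC(OO1)O2 | intermediate
4 | (S)-3-isopropyl-6-oxo-3-(triethylsilyloxy)heptanal | CC(=O)CC[C@@](CC=O)(O[Si](CC)(CC)CC)C(C)C | intermediate
5 | aldol: 2-hydroxy-5-isopropyl-2-methyl-5-(triethylsilyloxy)cyclopentane-1-carbaldehyde (silyloxy carbon as in 4, new centres unassigned) | O=CC1C(C)(O)CC[C@@]1(O[Si](CC)(CC)CC)C(C)C | intermediate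
6 | (R)-5-isopropyl-2-methyl-5-(triethylsilyloxy)cyclopent-1-ene-1-carbaldehyde | O=CC1=C(C)CC[C@@]1(O[Si](CC)(CC)CC)C(C)C | intermediate
7 | methyltriphenylphosphonium bromide | C[P+](c1ccccc1)(c1ccccc1)c1ccccc1.[Br-] | starting material
8 | methylenetriphenylphosphorane | C=P(c1ccccc1)(c1ccccc1)c1ccccc1 | intermediate
9 | (R)-1-isopropyl-3-methyl-2-vinylcyclopent-2-en-1-yl triethylsilyl ether (diene; C4 carries OSiEt3 and isopropyl) | C=CC1=C(C)CC[C@@]1(O[Si](CC)(CC)CC)C(C)C | intermediate
10 | ethyl diazoacetate | CCOC(=O)C=[N+]=[N-] | starting material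
11 | (tert-butyldimethylsilyloxy)acetaldehyde | CC(C)(C)[Si](C)(C)OCC=O | starting material
12 | ethyl 4-(tert-butyldimethylsilyloxy)-2-diazo-3-hydroxybutanoate (racemic) | CCOC(=O)C(=[N+]=[N-])C(O)CO[Si](C)(C)C(C)(C)C | intermediate
13 | 3-O-dichlorophosphate of 12 | CCOC(=O)C(=[N+]=[N-])C(CO[Si](C)(C)C(C)(C)C)OP(=O)(Cl)Cl | intermediate
14 | ethyl (E)-4-(tert-butyldimethylsilyloxy)-2-diazobut-3-enoate | CCOC(=O)C(=[N+]=[N-])/C=C/O[Si](C)(C)C(C)(C)C | intermediate
15 | cis-divinylcyclopropane: ethyl 1-[(E)-2-(tert-butyldimethylsilyloxy)vinyl]-2-[(R)-5-isopropyl-2-methyl-5-(triethylsilyloxy)cyclopent-1-en-1-yl]cyclopropane-1-carboxylate, siloxyvinyl cis to cyclopentenyl, absolute configuration as in the SMILES | CCOC(=O)[C@]1(/C=C/O[Si](C)(C)C(C)(C)C)C[C@H]1C2=C(C)CC[C@@]2(O[Si](CC)(CC)CC)C(C)C | intermediate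
16 | bicyclic diene ester: CO2Et on C8, C5=C6 and C8=C9, 10α-OTBS, 4β-OSiEt3, 4α-isopropyl, 1β-methyl | CCOC(=O)C1=C[C@@H](O[Si](C)(C)C(C)(C)C)[C@@]2(C)CC[C@@](O[Si](CC)(CC)CC)(C(C)C)C2=CC1 | intermediate
17 | C6 alkylborane (6α-BH2, 5α-H, otherwise as 16) | CCOC(=O)C1=C[C@@H](O[Si](C)(C)C(C)(C)C)[C@@]2(C)CC[C@@](O[Si](CC)(CC)CC)(C(C)C)[C@@H]2[C@@H](B)C1 | intermediate
18 | 6α-alcohol: CO2Et on C8, C8=C9, 6α-OH, 5α-H, 10α-OTBS, 4β-OSiEt3, 1β-methyl | CCOC(=O)C1=C[C@@H](O[Si](C)(C)C(C)(C)C)[C@@]2(C)CC[C@@](O[Si](CC)(CC)CC)(C(C)C)[C@@H]2[C@@H](O)C1 | intermediate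
19 | diol: 10α-(tert-butyldimethylsilyloxy)-4β-(triethylsilyloxy)-5α-dauc-8-ene-6α,14-diol (1β-methyl) | OCC1=C[C@@H](O[Si](C)(C)C(C)(C)C)[C@@]2(C)CC[C@@](O[Si](CC)(CC)CC)(C(C)C)[C@@H]2[C@@H](O)C1 | intermediate
20 | 14-O-mesylate of 19 (6α-OH free) | CS(=O)(=O)OCC1=C[C@@H](O[Si](C)(C)C(C)(C)C)[C@@]2(C)CC[C@@](O[Si](CC)(CC)CC)(C(C)C)[C@@H]2[C@@H](O)C1 | intermediate
21 | 10α-(tert-butyldimethylsilyloxy)-4β-(triethylsilyloxy)-5α-dauc-8-en-6α-ol (1β-methyl) | CC1=C[C@@H](O[Si](C)(C)C(C)(C)C)[C@@]2(C)CC[C@@](O[Si](CC)(CC)CC)(C(C)C)[C@@H]2[C@@H](O)C1 | intermediate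
22 | 4-methoxybenzoyl chloride | COc1ccc(cc1)C(Cl)=O | starting material
23 | 10α-(tert-butyldimethylsilyloxy)-4β-(triethylsilyloxy)-5α-dauc-8-en-6α-yl 4-methoxybenzoate | COc1ccc(C(=O)O[C@H]2CC(C)=C[C@@H](O[Si](C)(C)C(C)(C)C)[C@@]3(C)CC[C@@](O[Si](CC)(CC)CC)(C(C)C)[C@H]23)cc1 | intermediate
24 | 4β,10α-dihydroxy-5α-dauc-8-en-6α-yl 4-methoxybenzoate (1β-methyl; CNP0211568.1) | COc1ccc(C(=O)O[C@H]2CC(C)=C[C@@H](O)[C@@]3(C)CC[C@@](O)(C(C)C)[C@H]23)cc1 | target

**Totals**
Total step count: 12. Longest linear sequence: 10 steps (steps 1–4 and 7–12, from 1).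

**Steps most likely to fail**

Step 7. The siloxy-substituted vinylcarbenoid may decompose or react at its vinylogous terminus before it cyclopropanates. Catalyst control of the vinyl face may also be eroded by the adjacent C4 centre, and the Cope shift may stall because the C1 terminus carries a Z methyl group. The fallback replaces the enol ether by an alkynylcarbenoid and a boron substituent; it sets out from diene 9 and ethyl diazoacetate 10 and comes back at 16. CuI-catalysed coupling of 10 with trimethylsilylacetylene gives ethyl 4-(trimethylsilyl)but-3-ynoate F1, and diazo transfer (4-acetamidobenzenesulfonyl azide, DBU) gives ethyl 2-diazo-4-(trimethylsilyl)but-3-ynoate F2. Rh2(S-DOSP)4-catalysed cyclopropanation of the vinyl group of 9 with this robust donor–acceptor carbenoid gives the alkynylcyclopropane F3, with the alkyne cis to the cyclopentenyl group. K2CO3 in ethanol frees the terminal alkyne F4, and hydroboration with pinacolborane and catalytic Cp2Zr(H)Cl gives the (E)-alkenylboronate F5. This cis-divinylcyclopropane tolerates heating in toluene and should undergo the same boat Cope shift to the C10 allylic boronate F6, with boron α. Oxidation with NaBO3·4H2O, with retention, gives the C10 alcohol F7, and TBSOTf/2,6-lutidine returns 16.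

Step 8. Borane may add to the β face (cis fusion), or may attack the conjugated ester, also intramolecularly from the first-formed alkylborane, before the hindered alkene has reacted. The fallback uses anti addition in place of syn addition, so that the other face of the alkene serves; it sets out from 16 and comes back at 19. Buffered mCPBA (NaHCO3) epoxidises the electron-rich C5=C6 bond chemoselectively, on the β face if that is the open one, to the 5β,6β-epoxide F8. Cp2TiCl (trivalent titanium, from Cp2TiCl2 and Zn) opens it to the tertiary C5 radical, which takes a hydrogen atom from 1,4-cyclohexadiene anti to the titanium alkoxide to give the trans-fused 6β-alcohol F9 (5α-H). Mitsunobu esterification with 4-nitrobenzoic acid (PPh3, diisopropyl azodicarboxylate) inverts C6 to the 6α-(4-nitrobenzoate) F10. i-Bu2AlH under the conditions of step 9 cleaves this ester and reduces the ethyl ester to give 19.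

Step 10. Hydride may be delivered with allylic shift to give the exocyclic alkene, or the primary allylic sulfonate may ionise or be lost before reduction. The fallback uses π-allylpalladium hydrogenolysis in place of sulfonate displacement; it sets out from 19 and comes back at 21. Selective acetylation of the primary allylic hydroxyl (Ac2O, 2,4,6-collidine, −20 °C) gives the allylic acetate F11. Pd(PPh3)4 (zerovalent palladium) with Bu3SnH then transfers hydride to the less hindered CH2 terminus of the allyl complex to give 21.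

**Further compounds**
F1 | step 7 | ethyl 4-(trimethylsilyl)but-3-ynoate | CCOC(=O)CC#C[Si](C)(C)C
F2 | step 7 | ethyl 2-diazo-4-(trimethylsilyl)but-3-ynoate | CCOC(=O)C(=[N+]=[N-])C#C[Si](C)(C)C
F3 | step 7 | alkynylcyclopropane: ethyl 2-[(R)-5-isopropyl-2-methyl-5-(triethylsilyloxy)cyclopent-1-en-1-yl]-1-[(trimethylsilyl)ethynyl]cyclopropane-1-carboxylate, alkyne cis to cyclopentenyl | CCOC(=O)[C@]1(C#C[Si](C)(C)C)C[C@H]1C2=C(C)CC[C@@]2(O[Si](CC)(CC)CC)C(C)C
F4 | step 7 | terminal alkyne: 1-ethynyl analogue of F3 | CCOC(=O)[C@]1(C#C)C[C@H]1C2=C(C)CC[C@@]2(O[Si](CC)(CC)CC)C(C)C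
F5 | step 7 | (E)-alkenylboronate: 1-[(E)-2-(pinacolboryl)vinyl] analogue of F3 | CCOC(=O)[C@]1(/C=C/B3OC(C)(C)C(C)(C)O3)C[C@H]1C2=C(C)CC[C@@]2(O[Si](CC)(CC)CC)C(C)C
F6 | step 7 | C10 allylic boronate: 10α-pinacolboryl analogue of 16 | CCOC(=O)C1=C[C@@H](B3OC(C)(C)C(C)(C)O3)[C@@]2(C)CC[C@@](O[Si](CC)(CC)CC)(C(C)C)C2=CC1
F7 | step 7 | C10 alcohol: 10α-hydroxy analogue of 16 | CCOC(=O)C1=C[C@@H](O)[C@@]2(C)CC[C@@](O[Si](CC)(CC)CC)(C(C)C)C2=CC1
F8 | step 8 | 5β,6β-epoxide of 16 | CCOC(=O)C1=C[C@@H](O[Si](C)(C)C(C)(C)C)[C@@]2(C)CC[C@@](O[Si](CC)(CC)CC)(C(C)C)[C@]23O[C@@H]3C1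
F9 | step 8 | 6β-alcohol: C6 epimer of 18 (5α-H) | CCOC(=O)C1=C[C@@H](O[Si](C)(C)C(C)(C)C)[C@@]2(C)CC[C@@](O[Si](CC)(CC)CC)(C(C)C)[C@@H]2[C@H](O)C1
F10 | step 8 | 6α-(4-nitrobenzoate) of 18 | CCOC(=O)C1=C[C@@H](O[Si](C)(C)C(C)(C)C)[C@@]2(C)CC[C@@](O[Si](CC)(CC)CC)(C(C)C)[C@@H]2[C@@H](OC(=O)c3ccc(cc3)[N+](=O)[O-])C1
F11 | step 10 | 14-O-acetate of 19 (6α-OH free) | CC(=O)OCC1=C[C@@H](O[Si](C)(C)C(C)(C)C)[C@@]2(C)CC[C@@](O[Si](CC)(CC)CC)(C(C)C)[C@@H]2[C@@H](O)C1
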